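**Plan**

- Retrosynthesis: the O–CH3 bonds at C5 and C7 are cut first. Next comes the C4a–C5 bond of ring A, which unfolds ring A into a methyl 2-methoxy-3-oxobutanoate chain bound through C8 to C8a of a (2S)-2-aryl-2,3-dihydro-4H-pyran-4-one (ring C).
- The chain is cut at C7–C8; for this acylation C8 is made a malonate-type carbon by a temporary allyl ester. Ring C is cut at O1–C8a and C4–C4a into an (S)-3-aryl-3-hydroxypropanoate and allyl acetoacetate.
- Forward: ring B is bought with the aryl ketone, ring C is closed second (Claisen acylation, then cyclodehydration), the C5–C7 unit is joined to C8, the allyl ester is removed, ring A is closed last, and the two phenols are methylated.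
- Enabling feature: ring A bears oxygen on C5, C7 and C8a in the 1,3,5 pattern of a folded polyketide, with the C6 methoxy group on the carbon between C5 and C7. It shares C4a and C8a with a dihydropyranone in which C4a is the alpha carbon of a vinylogous ester, so a beta-keto ester chain on C8a can be folded onto C4a of a ring C that is already in place.
- Stereochemistry: the only stereocentre, C2, is set in step 1 by asymmetric transfer hydrogenation of the aryl ketone; its C–O bond is not broken afterwards.

Key step: step 7

Remark on numbering: flavanone numbering is used for the pyranones 5 and 9 to 11 (pyranone C5 = C4a, pyranone C6 = C8a, then C8 methylene, C7 ketone, C6 methoxy carbon, C5 ester carbon).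

Remark on the design: a 6-methylpyranone is not used as the carrier of the chain, because strong bases would remove its C3 proton first and a methoxymalonyl donor would only be deprotonated. C8 is therefore introduced as an ester-activated carbon that can be acylated under soft enolisation.

Assumption: 4 and 9 to 12 are drawn as keto forms; they will be enol and epimer mixtures at carbons that later become sp2, which is taken to be without consequence.

**Step 1**
Reactants: 1 ethyl 3-(3,4-dimethoxyphenyl)-3-oxopropanoate
Product: 2 ethyl (3S)-3-(3,4-dimethoxyphenyl)-3-hydroxypropanoate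
Conditions: RuCl[(S,S)-TsDPEN](p-cymene) (1 mol %), HCO2H/Et3N (5:2), EtOAc, 40 °C
Reagents that add atoms: none
Why: Noyori–Ikariya asymmetric transfer hydrogenation of an aryl ketone; by the usual aryl-ketone model the (S,S)-TsDPEN ruthenium hydride should give the (S)-carbinol (the later C2), and the ester is not touched.

**Step 2**
Reactants: 2 ethyl (3S)-3-(3,4-dimethoxyphenyl)-3-hydroxypropanoate; 3 allyl acetoacetate (prop-2-en-1-yl 3-oxobutanoate)
Product: 5 prop-2-en-1-yl 2-[(2S)-2-(3,4-dimethoxyphenyl)-4-oxo-3,4-dihydro-2H-pyran-6-yl]acetate, via diketo ester 4 (not isolated)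
Conditions: LiN(iPr)2 (7 equiv), 3 (3.5 equiv), THF, −78 to 0 °C; then 2, −78 to −20 °C; 1 M HCl quench; crude 4, CF3CO2H (2 equiv), CH2Cl2, 0 °C, short contact
Reagents that add atoms: none
Why: Claisen-type acylation of the Weiler dianion of 3 at its terminal carbon by the ester of 2 (the excess dianion covers the alkoxide and the acidic product) forms C4–C4a and gives 4, whose hydroxyl then adds to the future C8a ketone and loses water under acid to the vinylogous ester of ring C; the benzylic C–O bond is not broken, so the configuration is retained.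

**Step 3**
Reactants: 6 dimethyl methoxymalonate (dimethyl 2-methoxypropanedioate)
Product: 7 2,3-dimethoxy-3-oxopropanoic acid (methyl hydrogen methoxymalonate, racemic)
Conditions: KOH (1.0 equiv), MeOH, 0 °C to rt; then 1 M HCl, extraction
Reagents that add atoms: potassium hydroxide, [K+].[OH-]
Why: Mono-saponification of a malonic diester; the carboxylate formed in the first hydrolysis shields the second ester from hydroxide.

**Step 4**
Reactants: 7 2,3-dimethoxy-3-oxopropanoic acid
Product: 8 methyl 3-chloro-2-methoxy-3-oxopropanoate (racemic, used crude at once)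
Conditions: (COCl)2 (1.2 equiv), DMF (cat.), CH2Cl2, 0 °C to rt; evaporate
Reagents that add atoms: oxalyl chloride, O=C(Cl)C(Cl)=O
Why: Acid chloride formation through the chloroiminium salt from DMF and oxalyl chloride (Vilsmeier-type activation); immediate use avoids ketene-type self-condensation.

**Step 5**
Reactants: 5 prop-2-en-1-yl 2-[(2S)-2-(3,4-dimethoxyphenyl)-4-oxo-3,4-dihydro-2H-pyran-6-yl]acetate; 8 methyl 3-chloro-2-methoxy-3-oxopropanoate
Product: 9 1-(prop-2-en-1-yl) 5-methyl 2-[(2S)-2-(3,4-dimethoxyphenyl)-4-oxo-3,4-dihydro-2H-pyran-6-yl]-4-methoxy-3-oxopentanedioate (epimers at both chain CH carbons)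
Conditions: MgCl2 (1.5 equiv), Et3N (3 equiv), MeCN, 0 °C; then 8 (1.3 equiv), 0 °C to rt; 1 M HCl work-up
Reagents that add atoms: none
Why: Rathke-type soft enolisation and C-acylation; MgCl2 and Et3N should deprotonate only the C8–H flanked by the allyl ester and C8a, and the magnesium enolate is acylated on carbon by 8 to form C7–C8, while the C3 protons are left alone so C2 is safe.

**Step 6**
Reactants: 9 1-(prop-2-en-1-yl) 5-methyl 2-[(2S)-2-(3,4-dimethoxyphenyl)-4-oxo-3,4-dihydro-2H-pyran-6-yl]-4-methoxy-3-oxopentanedioate
Product: 11 methyl 4-[(2S)-2-(3,4-dimethoxyphenyl)-4-oxo-3,4-dihydro-2H-pyran-6-yl]-2-methoxy-3-oxobutanoate (both epimers at the methoxy carbon), via beta-keto acid 10 (not isolated)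
Conditions: Pd(PPh3)4 (5 mol %), morpholine (3 equiv), THF, rt
Reagents that add atoms: none
Why: Tsuji–Trost deallylation; zerovalent palladium ionises the allyl ester, morpholine takes up the allyl fragment, and beta-keto acid 10 loses CO2 at room temperature, which removes the temporary activating group from C8 without acid or strong base.

**Step 7**
Reactants: 11 methyl 4-[(2S)-2-(3,4-dimethoxyphenyl)-4-oxo-3,4-dihydro-2H-pyran-6-yl]-2-methoxy-3-oxobutanoate
Product: 13 (2S)-2-(3,4-dimethoxyphenyl)-5,7-dihydroxy-6-methoxy-2,3-dihydro-4H-chromen-4-one ((2S)-5,7-dihydroxy-6,3',4'-trimethoxyflavanone), via ring A trione 12 (not isolated)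
Conditions: Mg(OMe)2 (4 equiv), MeOH, 50 °C; then cold 1 M HCl
Reagents that add atoms: none
Why: Proposed new method: Mg(OMe)2 reversibly removes a proton from C8 of 11, the methylene between the C7 ketone and the vinylogous-ester carbon C8a, and the magnesium-bound extended enolate, which carries nucleophilic character at C4a, adds to the C5 ester carbonyl; loss of methoxide gives trione 12, which enolises twice to the 5,7-dihydroxy-6-methoxy arene. The closest known reaction type is the Mg(OMe)2-promoted Claisen cyclisation of 3,5,7-triketo esters to acylphloroglucinols (the laboratory counterpart of the chalcone synthase fold), here applied to a chain whose C8a carbonyl is locked as the enol ether of ring C. Ring A closes by a 6-(enolexo)-exo-trig attack of C4a on the ester. No stereocentre is formed: C6 becomes sp2, so both epimers of 11 converge, and C2 is a spectator that should survive because the C4 carbonyl is tied up in the chelated enolate and later in the 5-phenoxide chelate, which keeps C3 from being deprotonated. The step needs Claisen over aldol closure, and the substrate secures this because the only aldol that could form a six-membered ring (C6 onto C4) would make C6 quaternary and cannot aromatise, so it stays reversible, while attack from C8 on C5 would need a four-membered ring. Aromatisation of 12 makes the productive closure irreversible.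

**Step 8**
Reactants: 13 (2S)-2-(3,4-dimethoxyphenyl)-5,7-dihydroxy-6-methoxy-2,3-dihydro-4H-chromen-4-one
Product: 14 (2S)-2-(3,4-dimethoxyphenyl)-5,6,7-trimethoxy-2,3-dihydro-4H-chromen-4-one ((2S)-5,6,7,3',4'-pentamethoxyflavanone)
Conditions: MeI (10 equiv), Ag2O (4 equiv), 4 Å sieves, CH2Cl2, rt, dark
Reagents that add atoms: iodomethane, CI
Why: Purdie methylation; Ag2O activates iodomethane and takes up HI under nearly neutral conditions, so both phenols, including the hydrogen-bonded 5-OH, should be methylated without the alkoxide or carbonate bases that open ring C to the chalcone and racemise C2.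

**Compound list**

1 | ethyl 3-(3,4-dimethoxyphenyl)-3-oxopropanoate | CCOC(=O)CC(=O)c1ccc(OC)c(OC)c1 | starting material
2 | ethyl (3S)-3-(3,4-dimethoxyphenyl)-3-hydroxypropanoate | CCOC(=O)C[C@H](O)c1ccc(OC)c(OC)c1 | intermediate
3 | allyl acetoacetate (prop-2-en-1-yl 3-oxobutanoate) | CC(=O)CC(=O)OCC=C | starting material
4 | prop-2-en-1-yl (7S)-7-(3,4-dimethoxyphenyl)-7-hydroxy-3,5-dioxoheptanoate | C=CCOC(=O)CC(=O)CC(=O)C[C@H](O)c1ccc(OC)c(OC)c1 | intermediate
5 | prop-2-en-1-yl 2-[(2S)-2-(3,4-dimethoxyphenyl)-4-oxo-3,4-dihydro-2H-pyran-6-yl]acetate | COc1ccc([C@@H]2CC(=O)C=C(CC(=O)OCC=C)O2)cc1OC | intermediate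
6 | dimethyl methoxymalonate | COC(C(=O)OC)C(=O)OC | starting material
7 | 2,3-dimethoxy-3-oxopropanoic acid (methyl hydrogen methoxymalonate) | COC(C(=O)O)C(=O)OC | intermediate
8 | methyl 3-chloro-2-methoxy-3-oxopropanoate | COC(C(=O)Cl)C(=O)OC | intermediate
9 | 1-(prop-2-en-1-yl) 5-methyl 2-[(2S)-2-(3,4-dimethoxyphenyl)-4-oxo-3,4-dihydro-2H-pyran-6-yl]-4-methoxy-3-oxopentanedioate | COc1ccc([C@@H]2CC(=O)C=C(C(C(=O)OCC=C)C(=O)C(OC)C(=O)OC)O2)cc1OC | intermediate
10 | 2-[(2S)-2-(3,4-dimethoxyphenyl)-4-oxo-3,4-dihydro-2H-pyran-6-yl]-4,5-dimethoxy-3,5-dioxopentanoic acid | COc1ccc([C@@H]2CC(=O)C=C(C(C(=O)O)C(=O)C(OC)C(=O)OC)O2)cc1OC | intermediate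
11 | methyl 4-[(2S)-2-(3,4-dimethoxyphenyl)-4-oxo-3,4-dihydro-2H-pyran-6-yl]-2-methoxy-3-oxobutanoate | COc1ccc([C@@H]2CC(=O)C=C(CC(=O)C(OC)C(=O)OC)O2)cc1OC | intermediate
12 | (2S)-2-(3,4-dimethoxyphenyl)-6-methoxy-2,3-dihydro-4H-chromene-4,5,7(4aH,6H)-trione (non-aromatic Claisen adduct) | COc1ccc([C@@H]2CC(=O)C3C(=O)C(OC)C(=O)C=C3O2)cc1OC | intermediate
13 | (2S)-2-(3,4-dimethoxyphenyl)-5,7-dihydroxy-6-methoxy-2,3-dihydro-4H-chromen-4-one | COc1ccc([C@@H]2CC(=O)c3c(cc(O)c(OC)c3O)O2)cc1OC | intermediate
14 | (2S)-2-(3,4-dimethoxyphenyl)-5,6,7-trimethoxy-2,3-dihydro-4H-chromen-4-one | COc1ccc([C@@H]2CC(=O)c3c(cc(OC)c(OC)c3OC)O2)cc1OC | target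

**Step count**

Total step count: 8
Longest linear sequence: 6 steps (steps 1, 2, 5, 6, 7 and 8 from 1); steps 3 and 4 form the side branch from 6.

**Steps most likely to fail**

Step 7 (proposed new method). The chelated enolate may close onto the C5 ester too slowly. Methoxide could then cleave the C6–C7 bond of the beta-keto ester (retro-Claisen), or ring C could open by elimination across C2–C3 with loss of configuration. The fallback uses known chemistry and gives up the Claisen fold. It sets out from 1, which is condensed thermally with 3,4,5-trimethoxyphenol (neat, about 240 °C, Mentzer pyrone synthesis) to 5,6,7,3',4'-pentamethoxyflavone F1. Asymmetric hydrogenation of the C2=C3 bond of F1 with a chiral N-heterocyclic carbene ruthenium catalyst (Ru(cod)(2-methylallyl)2, chiral imidazolinium salt, KOtBu, H2), with the ligand enantiomer that leads to 2S, should give the flavanone together with over-reduced (2S)-5,6,7,3',4'-pentamethoxyflavan-4-ol F2. Oxidation of the mixture with Dess–Martin periodinane brings the sequence back to the route at 14.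

Step 5. Enolisation of 5 by MgCl2 and Et3N may be incomplete. The enolate may be acylated on oxygen or at C4a, and 8 may be consumed through ketene formation and self-condensation. The fallback reverses the polarity of the C7 bond formation. It sets out from 5, which is deallylated with Pd(PPh3)4 and morpholine to 2-[(2S)-2-(3,4-dimethoxyphenyl)-4-oxo-3,4-dihydro-2H-pyran-6-yl]acetic acid F3. Carbonyldiimidazole in THF converts this into (2S)-2-(3,4-dimethoxyphenyl)-6-[2-(1H-imidazol-1-yl)-2-oxoethyl]-2,3-dihydro-4H-pyran-4-one F4. Treatment of F4 with 7, MgCl2 and Et3N (Masamune–Brooks decarboxylative Claisen condensation) should form the C6–C7 bond with loss of CO2 and return to the route at 11, so that 8, 9 and 10 are not needed.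

Step 2. Proton transfer between the dianion and the ester or the acidic product may stop the acylation. The lithium aldolate of 2 may undergo retro-aldol cleavage, and the electron-rich benzylic C–O bond may ionise during the acid treatment with erosion of the configuration at C2. The fallback replaces the ester Claisen condensation by a ketone synthesis through a chelated tetrahedral intermediate. It sets out from 2, which is converted with Me(MeO)NH·HCl and iPrMgCl (THF, −20 °C) into (3S)-3-(3,4-dimethoxyphenyl)-3-hydroxy-N-methoxy-N-methylpropanamide F5. Addition of the dianion of 3 to F5 releases the diketone only on quench and comes back to the route at 4, which is then cyclised to 5 with pyridinium p-toluenesulfonate in CH2Cl2 in place of CF3CO2H.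

**Further compounds**

F1 | step 7 | 5,6,7,3',4'-pentamethoxyflavone | COc1ccc(-c2cc(=O)c3c(OC)c(OC)c(OC)cc3o2)cc1OC
F2 | step 7 | (2S)-5,6,7,3',4'-pentamethoxyflavan-4-ol (C4 epimers) | COc1ccc([C@@H]2CC(O)c3c(cc(OC)c(OC)c3OC)O2)cc1OC
F3 | step 5 | 2-[(2S)-2-(3,4-dimethoxyphenyl)-4-oxo-3,4-dihydro-2H-pyran-6-yl]acetic acid | COc1ccc([C@@H]2CC(=O)C=C(CC(=O)O)O2)cc1OC
F4 | step 5 | (2S)-2-(3,4-dimethoxyphenyl)-6-[2-(1H-imidazol-1-yl)-2-oxoethyl]-2,3-dihydro-4H-pyran-4-one | COc1ccc([C@@H]2CC(=O)C=C(CC(=O)n3ccnc3)O2)cc1OC
F5 | step 2 | (3S)-3-(3,4-dimethoxyphenyl)-3-hydroxy-N-methoxy-N-methylpropanamide | CON(C)C(=O)C[C@H](O)c1ccc(OC)c(OC)c1
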